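# Proposed total synthesis of (2S)-5,7-dihydroxy-2-(8-hydroxy-2,2-dimethyl-2H-chromen-6-yl)-2,3-dihydro-4H-chromen-4-one (EANPDB:LEGU_00166)

## Retrosynthetic overview

- The three phenols are freed last from MOM ethers; before that, ring C of the protected flavanone is disconnected at two bonds at once, O1–C8a and C4–C4a.
- Key step: a fluoride-triggered aryne annulation. The C2 alkoxide of an (S)-β-silyloxy morpholine amide adds to 3,5-bis(methoxymethoxy)benzyne (triple bond C4a≡C8a), and the C4a carbanion then closes ring C on the amide carbonyl C4.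
- Enabling feature: in ring A, O1 (on C8a) and the carbonyl carbon C4 (on C4a) sit on neighbouring carbons, and C4a is flanked on its other side by the C5 oxygen. Ring A is therefore the retron of a 3-alkoxyaryne whose polarisation puts the oxygen on C8a and the carbanion on C4a, while C2 keeps its C–O bond and its configuration.
- C2 is set beforehand by asymmetric transfer hydrogenation of a β-keto amide, made by crossed Claisen condensation on the chromene ester.
- Ring order: rings A and B are bought (phloroglucinol, methyl 3,4-dihydroxybenzoate); the dimethylpyran ring is formed first (aryl propargyl ether Claisen rearrangement/oxa-6π electrocyclisation), ring C last.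

Key step: step 10

Remark: the stereodescriptor at C2 in the SMILES corresponds to the (2S) configuration, and the route is planned for this enantiomer.

## Route

Step 1
Reactants: 1 phloroglucinol (benzene-1,3,5-triol)
Product: 2 3,5-bis(methoxymethoxy)phenol
Conditions: MOMCl (2.0 equiv), i-Pr2NEt (2.2 equiv), CH2Cl2/DMF, 0 °C → rt
Reagents that add atoms: chloromethyl methyl ether (MOMCl), COCCl
Why: Williamson-type O-alkylation of the phenol with MOMCl; two equivalents should give the bis-ether as the main statistical product, and the separable mono- and tris-ethers can be recycled.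

Step 2
Reactants: 2 3,5-bis(methoxymethoxy)phenol
Product: 3 2-bromo-3,5-bis(methoxymethoxy)phenol
Conditions: NBS (1.0 equiv), i-Pr2NH (10 mol%), CH2Cl2, −78 → 0 °C
Reagents that add atoms: N-bromosuccinimide (NBS), O=C1CCC(=O)N1Br
Why: Electrophilic aromatic bromination, amine-catalysed for ortho delivery from the phenol; C2 (ortho to OH) should be favoured over C4, which lies between two bulkier MOM ethers, and one equivalent at low temperature limits polybromination.

Step 3
Reactants: 3 2-bromo-3,5-bis(methoxymethoxy)phenol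
Product: 7 3,5-bis(methoxymethoxy)-2-(trimethylsilyl)phenyl trifluoromethanesulfonate, via aryl silyl ether 4 (not isolated), via aryllithium 5 (not isolated), via lithium phenoxide 6 (not isolated)
Conditions: HMDS, THF, 65 °C, then evaporation; n-BuLi, THF, −78 °C; Tf2O, −78 °C → rt
Reagents that add atoms: hexamethyldisilazane (HMDS), C[Si](C)(C)N[Si](C)(C)C; trifluoromethanesulfonic anhydride (Tf2O), O=S(=O)(OS(=O)(=O)C(F)(F)F)C(F)(F)F
Why: O-silylation, then bromine–lithium exchange followed by a 1,3 O→C silyl shift (retro-Brook rearrangement) places the silyl group on C2, and the liberated phenoxide is triflated, the standard entry to ortho-silylaryl triflates as fluoride-triggered aryne precursors.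

Step 4
Reactants: 8 methyl 3,4-dihydroxybenzoate; 9 3-chloro-3-methylbut-1-yne
Product: 10 methyl 3-hydroxy-4-[(2-methylbut-3-yn-2-yl)oxy]benzoate
Conditions: DBU (1.1 equiv), CuCl2·2H2O (1 mol%), MeCN, 0 °C
Reagents that add atoms: none
Why: Copper-catalysed propargylic substitution of the tertiary chloride by a phenoxide; the 4-OH, para to the ester, is the more acidic hydroxyl and should be alkylated selectively with one equivalent of base.

Step 5
Reactants: 10 methyl 3-hydroxy-4-[(2-methylbut-3-yn-2-yl)oxy]benzoate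
Product: 11 methyl 3-(methoxymethoxy)-4-[(2-methylbut-3-yn-2-yl)oxy]benzoate
Conditions: MOMCl, i-Pr2NEt, CH2Cl2, 0 → 40 °C
Reagents that add atoms: chloromethyl methyl ether (MOMCl), COCCl
Why: Standard MOM protection, so that no free phenol is present in the thermal rearrangement or in the later anionic steps.

Step 6
Reactants: 11 methyl 3-(methoxymethoxy)-4-[(2-methylbut-3-yn-2-yl)oxy]benzoate
Product: 15 methyl 8-(methoxymethoxy)-2,2-dimethyl-2H-chromene-6-carboxylate, via allenyl dienone 12 (not isolated), via allenylphenol 13 (not isolated), via quinone methide 14 (not isolated)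
Conditions: PhNEt2, 190 °C
Reagents that add atoms: none
Why: Aromatic propargyl Claisen rearrangement to C5, the only free ortho carbon, then tautomerisation, 1,5-hydrogen shift and oxa-6π electrocyclisation, the standard thermal route to 2,2-dimethyl-2H-chromenes.

Step 7
Reactants: 15 methyl 8-(methoxymethoxy)-2,2-dimethyl-2H-chromene-6-carboxylate; 16 4-acetylmorpholine
Product: 19 1-[8-(methoxymethoxy)-2,2-dimethyl-2H-chromen-6-yl]-3-(morpholin-4-yl)propane-1,3-dione, via amide enolate 17 (not isolated), via ketoamide enolate 18 (not isolated)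
Conditions: LDA (2.2 equiv), 16 (2.2 equiv), THF, −78 °C; then 15, −78 → 0 °C; sat. aq NH4Cl
Reagents that add atoms: none
Why: Crossed Claisen condensation of an amide enolate with a non-enolisable aryl ester; the second equivalent of enolate deprotonates the β-keto amide and drives the reaction.

Step 8
Reactants: 19 1-[8-(methoxymethoxy)-2,2-dimethyl-2H-chromen-6-yl]-3-(morpholin-4-yl)propane-1,3-dione
Product: 20 (3S)-3-hydroxy-3-[8-(methoxymethoxy)-2,2-dimethyl-2H-chromen-6-yl]-1-(morpholin-4-yl)propan-1-one
Conditions: RuCl[(S,S)-TsDPEN](p-cymene) (1 mol%), HCO2H/Et3N (5:2), CH2Cl2, 30 °C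
Reagents that add atoms: none
Why: Noyori asymmetric transfer hydrogenation of an aryl ketone; the (S,S)-catalyst delivers hydride to the face that gives (S)-1-arylalkanols (CH/π contact of the aryl group with the η6-arene in the six-membered transition state), which should set C2 as (S) because aryl outranks the CH2C(=O)N group.

Step 9
Reactants: 20 (3S)-3-hydroxy-3-[8-(methoxymethoxy)-2,2-dimethyl-2H-chromen-6-yl]-1-(morpholin-4-yl)propan-1-one
Product: 21 (3S)-3-[8-(methoxymethoxy)-2,2-dimethyl-2H-chromen-6-yl]-1-(morpholin-4-yl)-3-[(trimethylsilyl)oxy]propan-1-one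
Conditions: HMDS (0.6 equiv), TMSCl (2 mol%), CH2Cl2, rt; evaporation
Reagents that add atoms: hexamethyldisilazane (HMDS), C[Si](C)(C)N[Si](C)(C)C
Why: Silylation with HMDS masks the O–H so that the key step holds no proton source; ammonia is the only by-product and the labile silyl ether is used after evaporation.

Step 10
Reactants: 21 (3S)-3-[8-(methoxymethoxy)-2,2-dimethyl-2H-chromen-6-yl]-1-(morpholin-4-yl)-3-[(trimethylsilyl)oxy]propan-1-one; 7 3,5-bis(methoxymethoxy)-2-(trimethylsilyl)phenyl trifluoromethanesulfonate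
Product: 26 (2S)-5,7-bis(methoxymethoxy)-2-[8-(methoxymethoxy)-2,2-dimethyl-2H-chromen-6-yl]-2,3-dihydro-4H-chromen-4-one, via potassium alkoxide 22 (not isolated), via aryne 23 (not isolated), via aryl anion 24 (not isolated), via hemiaminal alkoxide 25 (not isolated)
Conditions: 7 (1.5 equiv), KF (4 equiv), 18-crown-6 (4 equiv), THF, −20 → 20 °C; then sat. aq NH4Cl, 0 °C
Reagents that add atoms: none
Why: Proposed new method: fluoride unmasks both partners without any proton source, cleaving the O–Si bond of 21 to the naked alkoxide 22 and triggering 1,2-elimination of 7 to the aryne 23; 22 adds to 23, the resulting aryl carbanion 24 attacks the morpholine amide carbonyl, and the tetrahedral adduct 25 releases the ketone only on mildly acidic work-up, so the base-labile flavanone never meets base. The closest known reactions are the fluoride-mediated annulation of arynes with salicylate esters to xanthones (phenoxide addition, then acyl substitution by the aryl anion) and the O–H insertion of aliphatic alcohols into arynes; new is the use of an aliphatic β-silyloxy amide, where the aryl anion is captured by the carbonyl instead of a proton. Ring C closes by 6-exo-trig attack of the C4a carbanion on C4, which forms the C4–C4a bond after the O1–C8a bond has formed. No stereocentre is created in the product: C2 is carried through with retention because its C–O bond is never broken, and the C4 hemiaminal centre of 25 is lost on work-up. The step needs regioselective O-addition at C8a, which the inductively withdrawing MOM-oxygen at C5 should secure by polarising the aryne so that negative charge develops at C4a next to it, and it needs C-acylation to beat protonation and E1cB loss of the aryloxide, which the aprotic medium, the poorly acidic α-CH2 of an amide and the six-membered transition state should secure. Retro-aldol cleavage of 22 is disfavoured because an amide enolate is a poor leaving group.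

Step 11
Reactants: 26 (2S)-5,7-bis(methoxymethoxy)-2-[8-(methoxymethoxy)-2,2-dimethyl-2H-chromen-6-yl]-2,3-dihydro-4H-chromen-4-one
Product: 27 (2S)-5,7-dihydroxy-2-(8-hydroxy-2,2-dimethyl-2H-chromen-6-yl)-2,3-dihydro-4H-chromen-4-one (target)
Conditions: HCl (0.5 M in MeOH), MeOH/THF, 40 °C
Reagents that add atoms: none
Why: Acid-catalysed transacetalisation of the three MOM ethers to methanol; the chelated 5-O-MOM and the vinylogous 7-O-MOM cleave easily, and dilute acid at 40 °C should spare the chromene double bond and the C2 centre.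

## Compound list

1 | phloroglucinol (benzene-1,3,5-triol) | Oc1cc(O)cc(O)c1 | starting material
2 | 3,5-bis(methoxymethoxy)phenol | COCOc1cc(O)cc(OCOC)c1 | intermediate
3 | 2-bromo-3,5-bis(methoxymethoxy)phenol | COCOc1cc(O)c(Br)c(OCOC)c1 | intermediate
4 | [2-bromo-3,5-bis(methoxymethoxy)phenoxy]trimethylsilane (aryl silyl ether, not isolated) | COCOc1cc(O[Si](C)(C)C)c(Br)c(OCOC)c1 | intermediate
5 | [2,4-bis(methoxymethoxy)-6-(trimethylsilyloxy)phenyl]lithium (aryllithium, not isolated) | COCOc1cc(O[Si](C)(C)C)c([Li])c(OCOC)c1 | intermediate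
6 | lithium 3,5-bis(methoxymethoxy)-2-(trimethylsilyl)phenolate (not isolated) | COCOc1cc([O-])c([Si](C)(C)C)c(OCOC)c1.[Li+] | intermediate
7 | 3,5-bis(methoxymethoxy)-2-(trimethylsilyl)phenyl trifluoromethanesulfonate | COCOc1cc(OS(=O)(=O)C(F)(F)F)c([Si](C)(C)C)c(OCOC)c1 | intermediate
8 | methyl 3,4-dihydroxybenzoate | COC(=O)c1ccc(O)c(O)c1 | starting material
9 | 3-chloro-3-methylbut-1-yne | CC(C)(Cl)C#C | starting material
10 | methyl 3-hydroxy-4-[(2-methylbut-3-yn-2-yl)oxy]benzoate | COC(=O)c1ccc(OC(C)(C)C#C)c(O)c1 | intermediate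
11 | methyl 3-(methoxymethoxy)-4-[(2-methylbut-3-yn-2-yl)oxy]benzoate | COC(=O)c1ccc(OC(C)(C)C#C)c(OCOC)c1 | intermediate
12 | methyl 5-(methoxymethoxy)-3-(3-methylbuta-1,2-dien-1-yl)-4-oxocyclohexa-1,5-diene-1-carboxylate (allenyl dienone, not isolated) | O=C1C(OCOC)=CC(C(=O)OC)=CC1C=C=C(C)C | intermediate
13 | methyl 4-hydroxy-3-(methoxymethoxy)-5-(3-methylbuta-1,2-dien-1-yl)benzoate (allenylphenol, not isolated) | COC(=O)c1cc(OCOC)c(O)c(C=C=C(C)C)c1 | intermediate
14 | methyl 5-(methoxymethoxy)-3-(3-methylbut-2-en-1-ylidene)-4-oxocyclohexa-1,5-diene-1-carboxylate (quinone methide, not isolated) | O=C1C(OCOC)=CC(C(=O)OC)=CC1=CC=C(C)C | intermediate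
15 | methyl 8-(methoxymethoxy)-2,2-dimethyl-2H-chromene-6-carboxylate | CC1(C)C=Cc2cc(C(=O)OC)cc(OCOC)c2O1 | intermediate
16 | 4-acetylmorpholine | CC(=O)N1CCOCC1 | starting material
17 | lithium 1-(morpholin-4-yl)ethen-1-olate (amide enolate, not isolated) | [Li+].[O-]C(=C)N1CCOCC1 | intermediate
18 | lithium enolate of 19 (ketoamide enolate, not isolated) | [Li+].[O-]C(=CC(=O)N1CCOCC1)c1cc2C=CC(C)(C)Oc2c(OCOC)c1 | intermediate
19 | 1-[8-(methoxymethoxy)-2,2-dimethyl-2H-chromen-6-yl]-3-(morpholin-4-yl)propane-1,3-dione | CC1(C)C=Cc2cc(C(=O)CC(=O)N3CCOCC3)cc(OCOC)c2O1 | intermediate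
20 | (3S)-3-hydroxy-3-[8-(methoxymethoxy)-2,2-dimethyl-2H-chromen-6-yl]-1-(morpholin-4-yl)propan-1-one | CC1(C)C=Cc2cc([C@@H](O)CC(=O)N3CCOCC3)cc(OCOC)c2O1 | intermediate
21 | (3S)-3-[8-(methoxymethoxy)-2,2-dimethyl-2H-chromen-6-yl]-1-(morpholin-4-yl)-3-[(trimethylsilyl)oxy]propan-1-one | CC1(C)C=Cc2cc([C@@H](O[Si](C)(C)C)CC(=O)N3CCOCC3)cc(OCOC)c2O1 | intermediate
22 | potassium (1S)-1-[8-(methoxymethoxy)-2,2-dimethyl-2H-chromen-6-yl]-3-(morpholin-4-yl)-3-oxopropan-1-olate (potassium alkoxide, not isolated) | CC1(C)C=Cc2cc([C@@H]([O-])CC(=O)N3CCOCC3)cc(OCOC)c2O1.[K+] | intermediate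
23 | 3,5-bis(methoxymethoxy)benzyne (1,2-didehydro-3,5-bis(methoxymethoxy)benzene; aryne, not isolated) | COCOC1=CC(OCOC)=CC#C1 | intermediate
24 | potassium 2-{(1S)-1-[8-(methoxymethoxy)-2,2-dimethyl-2H-chromen-6-yl]-3-(morpholin-4-yl)-3-oxopropoxy}-4,6-bis(methoxymethoxy)benzenide (aryl anion, not isolated) | CC1(C)C=Cc2cc([C@@H](Oc3cc(OCOC)cc(OCOC)[c-]3)CC(=O)N4CCOCC4)cc(OCOC)c2O1.[K+] | intermediate
25 | potassium (2S)-5,7-bis(methoxymethoxy)-2-[8-(methoxymethoxy)-2,2-dimethyl-2H-chromen-6-yl]-4-(morpholin-4-yl)-3,4-dihydro-2H-chromen-4-olate (hemiaminal alkoxide, C4 unassigned, not isolated) | CC1(C)C=Cc2cc([C@@H]3CC([O-])(N4CCOCC4)c4c(OCOC)cc(OCOC)cc4O3)cc(OCOC)c2O1.[K+] | intermediate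
26 | (2S)-5,7-bis(methoxymethoxy)-2-[8-(methoxymethoxy)-2,2-dimethyl-2H-chromen-6-yl]-2,3-dihydro-4H-chromen-4-one | CC1(C)C=Cc2cc([C@@H]3CC(=O)c4c(OCOC)cc(OCOC)cc4O3)cc(OCOC)c2O1 | intermediate
27 | (2S)-5,7-dihydroxy-2-(8-hydroxy-2,2-dimethyl-2H-chromen-6-yl)-2,3-dihydro-4H-chromen-4-one | CC1(C)C=Cc2cc([C@@H]3CC(=O)c4c(O)cc(O)cc4O3)cc(O)c2O1 | target

## Step count and risks

Total step count: 11. Longest linear sequence: 8 steps (steps 4 to 11, from methyl 3,4-dihydroxybenzoate); the aryne precursor 7 is made in 3 steps (steps 1 to 3) and joins at step 10.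

Steps most likely to fail:

**1. Step 10 (Proposed new method).** What may go wrong: the aryl carbanion is quenched by a proton or by silylation before it reaches the carbonyl; internal proton transfer from the α-CH2 leads to E1cB loss of the aryloxide; or the alkoxide attacks the sulfonyl group of 7 instead of the aryne. Ring C then does not close in the same pot. The fallback uses known chemistry in two operations, sets out from 20 (with 7) and comes back to the route at 26. The free alcohol 20 is O-arylated by O–H insertion into the aryne generated from 7 (KF, 18-crown-6, THF, −20 °C). The hydroxyl proton quenches the aryl anion, which should give the aryl ether (3S)-3-[3,5-bis(methoxymethoxy)phenoxy]-3-[8-(methoxymethoxy)-2,2-dimethyl-2H-chromen-6-yl]-1-(morpholin-4-yl)propan-1-one F1 with retention at C2. Ring C is then closed with reversed polarity by electrophilic amide activation (Tf2O, 2-fluoropyridine, CH2Cl2, −78 → 0 °C). The O-triflyl iminium triflate F2 is attacked at C4a by the phloroglucinol-type ring in an intramolecular Vilsmeier–Haack-type Friedel–Crafts acylation to give the cyclic iminium triflate F3, and aqueous NaHCO3 hydrolyses it to 26.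

**2. Step 2.** What may go wrong: poor site selectivity between C2 and C4 of the triply activated ring, and polybromination. The fallback sets out from 2 and comes back at 7; the position is fixed by directed ortho-metalation instead of electrophilic substitution. Isopropyl isocyanate (cat. Et3N, CH2Cl2, rt) converts 2 into the carbamate 3,5-bis(methoxymethoxy)phenyl N-(propan-2-yl)carbamate F4. In-situ N-silylation (TBSOTf, TMEDA, Et2O, 0 °C) gives the N-silyl carbamate F5. n-BuLi/TMEDA at −78 °C lithiates between the carbamate and a MOM ether to the aryllithium F6, and TMSCl gives the C-silylated N-silyl carbamate F7. Acidic work-up (aq NaHSO4) removes the N-silyl group to give the ortho-silyl carbamate 3,5-bis(methoxymethoxy)-2-(trimethylsilyl)phenyl N-(propan-2-yl)carbamate F8. DBU/Et2NH in MeCN at 40 °C cleaves the carbamate to the silylphenol 3,5-bis(methoxymethoxy)-2-(trimethylsilyl)phenol F9, which is triflated in the same pot with PhNTf2 to give 7.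

**3. Step 8.** What may go wrong: slow and poorly face-selective hydride transfer to the electron-rich, partly enolised β-keto amide. The fallback sets out from 19 and comes back at 20; it uses resolution instead of asymmetric catalysis. NaBH4 (MeOH, 0 °C) reduces 19 to the racemic alcohol rac-3-hydroxy-3-[8-(methoxymethoxy)-2,2-dimethyl-2H-chromen-6-yl]-1-(morpholin-4-yl)propan-1-one F10. Lipase-catalysed kinetic resolution (immobilised Candida antarctica lipase B, vinyl acetate, MTBE, 30 °C) should acetylate the (R)-alcohol (aryl as the large group, CH2 as the medium group) to the acetate (1R)-1-[8-(methoxymethoxy)-2,2-dimethyl-2H-chromen-6-yl]-3-(morpholin-4-yl)-3-oxopropyl acetate F11. The unreacted (S)-alcohol 20 is separated by chromatography.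

## Further compounds

F1 | step 10 | (3S)-3-[3,5-bis(methoxymethoxy)phenoxy]-3-[8-(methoxymethoxy)-2,2-dimethyl-2H-chromen-6-yl]-1-(morpholin-4-yl)propan-1-one | CC1(C)C=Cc2cc([C@@H](Oc3cc(OCOC)cc(OCOC)c3)CC(=O)N4CCOCC4)cc(OCOC)c2O1
F2 | step 10 | 4-{(3S)-3-[3,5-bis(methoxymethoxy)phenoxy]-3-[8-(methoxymethoxy)-2,2-dimethyl-2H-chromen-6-yl]-1-[(trifluoromethanesulfonyl)oxy]propylidene}morpholin-4-ium trifluoromethanesulfonate (O-triflyl iminium triflate, not isolated) | CC1(C)C=Cc2cc([C@@H](Oc3cc(OCOC)cc(OCOC)c3)CC(OS(=O)(=O)C(F)(F)F)=[N+]4CCOCC4)cc(OCOC)c2O1.[O-]S(=O)(=O)C(F)(F)F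
F3 | step 10 | 4-{(2S)-5,7-bis(methoxymethoxy)-2-[8-(methoxymethoxy)-2,2-dimethyl-2H-chromen-6-yl]-2,3-dihydro-4H-chromen-4-ylidene}morpholin-4-ium trifluoromethanesulfonate (cyclic iminium triflate, not isolated) | CC1(C)C=Cc2cc([C@@H]3CC(=[N+]4CCOCC4)c4c(OCOC)cc(OCOC)cc4O3)cc(OCOC)c2O1.[O-]S(=O)(=O)C(F)(F)F
F4 | step 2 | 3,5-bis(methoxymethoxy)phenyl N-(propan-2-yl)carbamate | COCOc1cc(OC(=O)NC(C)C)cc(OCOC)c1
F5 | step 2 | 3,5-bis(methoxymethoxy)phenyl N-[tert-butyl(dimethyl)silyl]-N-(propan-2-yl)carbamate (not isolated) | COCOc1cc(OC(=O)N(C(C)C)[Si](C)(C)C(C)(C)C)cc(OCOC)c1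
F6 | step 2 | [2-({[tert-butyl(dimethyl)silyl](propan-2-yl)carbamoyl}oxy)-4,6-bis(methoxymethoxy)phenyl]lithium (not isolated) | COCOc1cc(OC(=O)N(C(C)C)[Si](C)(C)C(C)(C)C)c([Li])c(OCOC)c1
F7 | step 2 | 3,5-bis(methoxymethoxy)-2-(trimethylsilyl)phenyl N-[tert-butyl(dimethyl)silyl]-N-(propan-2-yl)carbamate (not isolated) | COCOc1cc(OC(=O)N(C(C)C)[Si](C)(C)C(C)(C)C)c([Si](C)(C)C)c(OCOC)c1
F8 | step 2 | 3,5-bis(methoxymethoxy)-2-(trimethylsilyl)phenyl N-(propan-2-yl)carbamate | COCOc1cc(OC(=O)NC(C)C)c([Si](C)(C)C)c(OCOC)c1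
F9 | step 2 | 3,5-bis(methoxymethoxy)-2-(trimethylsilyl)phenol (not isolated) | COCOc1cc(O)c([Si](C)(C)C)c(OCOC)c1
F10 | step 8 | rac-3-hydroxy-3-[8-(methoxymethoxy)-2,2-dimethyl-2H-chromen-6-yl]-1-(morpholin-4-yl)propan-1-one | CC1(C)C=Cc2cc(C(O)CC(=O)N3CCOCC3)cc(OCOC)c2O1
F11 | step 8 | (1R)-1-[8-(methoxymethoxy)-2,2-dimethyl-2H-chromen-6-yl]-3-(morpholin-4-yl)-3-oxopropyl acetate | CC1(C)C=Cc2cc([C@H](OC(C)=O)CC(=O)N3CCOCC3)cc(OCOC)c2O1
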